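(The runs are calculated from invented constants; scatter was added.)

Read the target column of both runs against the side product A column before reckoning anything.

| flask | starting material | reagent | remark | time |
|---|---|---|---|---|
| amber | 0.80 M | 0.72 M | the very flask that is asked about, followed so far |  |
| green | 0.80 M | 1.4 M | run made earlier |  |
| flask | 0.80 M | 0.720 M |  | 3.0 min |

- amber (time / s: side product A / %, target / %): 10.0: 23.2, 11.4; 15.0: 28.2, 11.1; 25.0: 29.3, 8.1; 30.0: 28.9, 9.0; 40.0: 31.9, 7.2; 50.0: 34.3, 5.3
- green (time / min: side product A / %, target / %): 0.250: 26.1, 8.1; 0.333: 27.6, 6.2; 0.500: 28.8, 5.4; 0.833: 32.8, 2.2; 1.33: 39.3, 1.7; 2.00: 42.2, 1.5; 3.00: 49.4, 1.4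

(readings scatter by 1 percentage point)

1. share of side product A in side product A plus target at 0.20 s
2. share of side product A in side product A plus target at 6.0 s
3. share of side product A in side product A plus target at 3.0 min
4. which of side product A and target there is more of at 3.0 min



At 30.0 s, side product A reads 28.9% in amber and 28.8% in green, while target reads 9.0% against 5.4%. So I take the extra reagent to act on target and to leave side product A about where it is.

Down the target columns, amber falls from 11.4% to 5.3% between 10.0 s and 50.0 s, a rate of 0.0191 s⁻¹. Green falls from 8.1% to 2.2% between 0.250 min and 0.833 min, a rate of 0.0373 s⁻¹. Divided by the charged c(reagent), these give 0.0266 M⁻¹ s⁻¹ and 0.0266 M⁻¹ s⁻¹, about the same. I carry the first as the loss constant, the pseudo-first-order fall of target per unit of c(reagent), and it is a reading with the scatter of the readings.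

The last green rows stay between 1.7% and 1.4% despite that loss, so I read them as a plateau where making balances loss. Side product A agrees between the runs, so I assume the same making of target in amber. I then take the product c(target) times c(reagent) to be the same in both runs, so I put the amber plateau at 2.72%.

Going round once more, I put that plateau back in. The excess over it at 50.0 s shrinks by a factor 0.0830 up to 3.0 min, which gives target 2.94%. With green's last side product A reading, 49.4%, the amber share at 3.0 min is 94.4%, and side product A leads. The two earlier asked times lie before the first reading, so this reckoning gives no share for them.

The forecast says 58%, 64% and 95%, with side product A ahead, calling the loss of target “roughly first order in reagent”.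

The amber flask gives 66.1%, 68.5% and 95.0%, with side product A at 48.9% and target at 2.58%.

    starting material → target (k = 0.0297 s⁻¹)
    starting material → side product A (k = 0.0577 s⁻¹)
    starting material ⇌ intermediate (K = 10.2, k = 0.131 s⁻¹)
    starting material + target → side product B (k = 0.0111 M⁻¹ s⁻¹)
    reagent + target → over-reaction product (k = 0.0389 M⁻¹ s⁻¹)

The neighbouring flask has 0.18 M of reagent, so the loss constant gives it a rate of 0.00479 s⁻¹, slower than amber's. My reckoned plateau for it is 10.9%. Going round from amber's 11.4% at 10.0 s, taken as the neighbour's start, gives target 11.1% at 3.0 min, and green's last side product A reading again gives a share of 81.7%. The neighbouring flask holds target at 12.9% beside side product A at 48.8%, a share of 79.1%.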